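**Plan**

- Retrosynthesis: ring A is traced back to a 3-oxo-7-oxanorbornene ester by re-forming an oxygen bridge from the C3 oxygen to C6. The C2 oxygen is then exchanged for bromine, and ring bonds C1–C6 and C2–C3 are cut to give furan and a 3-bromopropiolate. The ester C–O bond and the chain C16–C17 bond are cut last.
- Enabling feature: in ring A (benzoate C1–C6, CO2R on C1, OH on C2 and C3) the atoms O–C3–C4–C5–C6 are the oxygen and four carbons of furan. C1–C2, with its ester and a heteroatom on C2, is a propiolate unit.
- Forward order: the C5 and C16 pieces are coupled to the chain alcohol, which is esterified with propiolic acid and brominated at the alkyne. The [4+2] addition with furan is the only ring-forming step. Bromine is then replaced by oxygen, the bridge is opened and ring A aromatises.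
- Stereochemistry: the single (S) centre (C18 of the chain) is bought in (S)-1-bromo-2-methylbutane and never sits next to a reacting atom. The bridgehead centres of the bicyclic intermediates are uncontrolled and are erased on aromatisation.

Key step: step 6

Remark: compounds 11 to 14 are assumed to be carried forward as mixtures of bridgehead (and C2 or C5) epimers, since every one of these centres becomes sp2 in step 8. Locants for 11–13 are those of the 7-oxabicyclo[2.2.1]heptane skeleton.

**Route**

Step 1
Reactants: 1 16-bromohexadecan-1-ol
Product: 2 (16-bromohexadecyloxy)(tert-butyl)dimethylsilane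
Conditions: tert-butyldimethylsilyl chloride (1.2 equiv), imidazole (2.0 equiv), CH2Cl2, 0 °C to rt
Reagents that add atoms: tert-butyldimethylsilyl chloride, CC(C)(C)[Si](C)(C)Cl
Why: Imidazole-mediated silylation of a primary alcohol should mask the hydroxyl for the Grignard coupling while leaving the primary bromide untouched.

Step 2
Reactants: 3 (S)-1-bromo-2-methylbutane; 2 (16-bromohexadecyloxy)(tert-butyl)dimethylsilane
Product: 5 tert-butyldimethyl{[(S)-18-methylicosyl]oxy}silane, via (S)-2-methylbutylmagnesium bromide 4 (not isolated)
Conditions: 3 (1.5 equiv), Mg, THF, 40 °C; then 2 (1.0 equiv), Li2CuCl4 (3 mol%), THF, −20 °C to rt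
Reagents that add atoms: none
Why: Kochi-type copper-catalysed sp3–sp3 cross-coupling of a primary alkyl Grignard reagent with a primary alkyl bromide should join C16 to C17; the stereocentre is beta to magnesium and is not touched, and the silyl ether is inert.

Step 3
Reactants: 5 tert-butyldimethyl{[(S)-18-methylicosyl]oxy}silane
Product: 6 (S)-18-methylicosan-1-ol
Conditions: p-toluenesulfonic acid monohydrate (10 mol%), MeOH/CH2Cl2 (1:1), rt
Reagents that add atoms: none
Why: Acid-catalysed methanolysis of a primary tert-butyldimethylsilyl ether should free the alcohol, with nothing else in the molecule able to react.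

Step 4
Reactants: 6 (S)-18-methylicosan-1-ol; 7 propiolic acid
Product: 8 (S)-18-methylicosyl propiolate
Conditions: 7 (2 equiv), p-toluenesulfonic acid monohydrate (5 mol%), toluene, Dean–Stark, reflux
Reagents that add atoms: none
Why: Fischer esterification driven by azeotropic removal of water is the established way to make propiolates of long-chain primary alcohols and avoids carbodiimide activation of the sensitive acid.

Step 5
Reactants: 8 (S)-18-methylicosyl propiolate
Product: 9 (S)-18-methylicosyl 3-bromopropiolate
Conditions: N-bromosuccinimide (1.15 equiv), AgNO3 (10 mol%), acetone, rt, dark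
Reagents that add atoms: N-bromosuccinimide, O=C1CCC(=O)N1Br
Why: Silver-catalysed electrophilic bromination of a terminal alkyne through the silver acetylide is the standard preparation of 3-bromopropiolates and does not affect the ester.

Step 6
Reactants: 9 (S)-18-methylicosyl 3-bromopropiolate; 10 furan
Product: 11 (S)-18-methylicosyl 3-bromo-7-oxabicyclo[2.2.1]hepta-2,5-diene-2-carboxylate (both bridgehead configurations)
Conditions: furan (6 equiv), toluene, sealed tube, 80 °C, 24–36 h
Reagents that add atoms: none
Why: A thermal, concerted [4+2] cycloaddition in which furan reacts as the diene through C2 and C5 and the ester- and bromine-polarised alkyne as the dienophile, the direct model being the Diels–Alder reaction of furan with methyl or ethyl 3-bromopropiolate. The six-membered carbocycle of the 7-oxanorbornadiene (the future ring A) is closed by intermolecular cycloaddition, both sigma bonds (future benzoate C1–C6 and C2–C3) forming suprafacially in one step while the furan oxygen becomes the one-atom bridge. The two bridgehead centres arise together and are tied to each other by the bicyclic frame; nothing relates them to the distant (S)-methyl centre, so both configurations form, which is harmless because both carbons become sp2 in step 8. No regiochemical control is needed because furan is symmetric, so the dienophile alone fixes the constitution: the ester carbon becomes C2 and the bromine-bearing carbon C3 of the bicycle. What the step does need is clean mono-addition without reversion, and this should be secured by the alkyne dienophile (cycloreversion would have to regenerate an alkyne), by the excess of furan and by holding the temperature at 80 °C so that the hindered bromoacrylate double bond of the adduct does not add a second furan.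

Step 7
Reactants: 11 (S)-18-methylicosyl 3-bromo-7-oxabicyclo[2.2.1]hepta-2,5-diene-2-carboxylate
Product: 13 (S)-18-methylicosyl 3-oxo-7-oxabicyclo[2.2.1]hept-5-ene-2-carboxylate (mixture of diastereomers in equilibrium with its enol), via morpholine enaminoester 12 (not isolated)
Conditions: morpholine (2.2 equiv), THF, 0 °C to rt; then 1 M aq HCl, THF, 0 °C to rt
Reagents that add atoms: water, O
Why: Morpholine should add to C3 of the vinylogous acyl bromide and expel bromide (addition–elimination, as with beta-halo acrylates), and the weakly donating vinylogous carbamate is then hydrolysed like any enamine by C2 protonation and attack of water on the iminium ion; no alkoxide is present, so the long-chain ester cannot transesterify, and the new C2 centre is left uncontrolled because it is destroyed in step 8.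

Step 8
Reactants: 13 (S)-18-methylicosyl 3-oxo-7-oxabicyclo[2.2.1]hept-5-ene-2-carboxylate
Product: 15 gentiside H [(S)-18-methylicosyl 2,3-dihydroxybenzoate], via hydroxydienone ester 14 (not isolated)
Conditions: 1,8-diazabicyclo[5.4.0]undec-7-ene (DBU, 1.2 equiv), degassed THF, 0 °C to rt, Ar; then 1 M aq HCl
Reagents that add atoms: none
Why: E1cB ring opening, the base-induced beta-elimination known for 7-oxanorbornene-2-carboxylates: the enolate of the beta-keto ester should expel the bridging oxygen from C1 (the only C–O bond beta to the C2 carbanion) with release of bicyclic strain, and the resulting 6-hydroxycyclohexa-2,4-dienone enolises at once to the arene, so the furan oxygen ends on benzoate C3 and the former ketone oxygen on C2.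

**Compound list**

1 | 16-bromohexadecan-1-ol | OCCCCCCCCCCCCCCCCBr | starting material
2 | (16-bromohexadecyloxy)(tert-butyl)dimethylsilane | CC(C)(C)[Si](C)(C)OCCCCCCCCCCCCCCCCBr | intermediate
3 | (S)-1-bromo-2-methylbutane | CC[C@H](C)CBr | starting material
4 | (S)-2-methylbutylmagnesium bromide (not isolated) | CC[C@H](C)C[Mg]Br | intermediate
5 | tert-butyldimethyl{[(S)-18-methylicosyl]oxy}silane | CC[C@H](C)CCCCCCCCCCCCCCCCCO[Si](C)(C)C(C)(C)C | intermediate
6 | (S)-18-methylicosan-1-ol | CC[C@H](C)CCCCCCCCCCCCCCCCCO | intermediate
7 | propiolic acid | C#CC(=O)O | starting material
8 | (S)-18-methylicosyl propiolate | CC[C@H](C)CCCCCCCCCCCCCCCCCOC(=O)C#C | intermediate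
9 | (S)-18-methylicosyl 3-bromopropiolate | CC[C@H](C)CCCCCCCCCCCCCCCCCOC(=O)C#CBr | intermediate
10 | furan | c1ccoc1 | starting material
11 | (S)-18-methylicosyl 3-bromo-7-oxabicyclo[2.2.1]hepta-2,5-diene-2-carboxylate (both bridgehead configurations) | CC[C@H](C)CCCCCCCCCCCCCCCCCOC(=O)C1=C(Br)C2OC1C=C2 | intermediate
12 | (S)-18-methylicosyl 3-(morpholin-4-yl)-7-oxabicyclo[2.2.1]hepta-2,5-diene-2-carboxylate (both bridgehead configurations, not isolated) | CC[C@H](C)CCCCCCCCCCCCCCCCCOC(=O)C1=C(N3CCOCC3)C2OC1C=C2 | intermediate
13 | (S)-18-methylicosyl 3-oxo-7-oxabicyclo[2.2.1]hept-5-ene-2-carboxylate (mixture of diastereomers) | CC[C@H](C)CCCCCCCCCCCCCCCCCOC(=O)C1C(=O)C2OC1C=C2 | intermediate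
14 | (S)-18-methylicosyl 5-hydroxy-6-oxocyclohexa-1,3-diene-1-carboxylate (both configurations at C5, not isolated) | CC[C@H](C)CCCCCCCCCCCCCCCCCOC(=O)C1=CC=CC(O)C1=O | intermediate
15 | gentiside H, (S)-18-methylicosyl 2,3-dihydroxybenzoate | CC[C@H](C)CCCCCCCCCCCCCCCCCOC(=O)c1cccc(O)c1O | target

**Step count**

Total steps: 8. Longest linear sequence: 8 steps (1 → 2 → 5 → 6 → 8 → 9 → 11 → 13 → 15).

**Steps most likely to fail**

Step 8 (bridge opening and aromatisation). The stabilised beta-keto ester enolate may expel the bridging oxygen only slowly, because its pi system is poorly aligned with the C1–O bond. Prolonged exposure to base would then allow retro-Claisen cleavage or air oxidation of the catecholate. The fallback reverses the polarity of the bond cleavage. Setting out from 13, BF3·OEt2 (1.1 equiv) in CH2Cl2 at −20 to 0 °C activates the bridging oxygen as a leaving group, and the enol tautomer of 13, a 3-hydroxy-7-oxanorbornadiene, supplies the electron push. This is the acid-catalysed isomerisation of 7-oxanorbornadienes to phenols. Ionisation at C1 is favoured because it gives an oxocarbenium ion, so the oxygen pattern should be the same, and the sequence passes through protonated 14 and comes back to the route at 15. This fallback makes no compound outside the list (F0).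

Step 7 (bromide-to-oxygen exchange). After displacement of bromide the nitrogen lone pair may push open the C1–O bridge faster than C2 is protonated and hydrolysed. The ring would then aromatise with the amine retained at C2 and the oxygen pattern would be lost. Any 13 that opens under the acid would merely arrive at 15 early. The fallback uses an oxygen nucleophile matched to the ester so that transesterification is degenerate, and passes through a ketal that has no C2=C3 double bond and hence no push on the bridge. Setting out from 11, alcohol 6 (3 equiv) and NaH (1.1 equiv) in THF give sodium (S)-18-methylicosan-1-olate F1. This adds to C3 and displaces bromide to give the enol ether (S)-18-methylicosyl 3-{[(S)-18-methylicosyl]oxy}-7-oxabicyclo[2.2.1]hepta-2,5-diene-2-carboxylate F2. F2 takes up a second molecule of 6 under alkoxide catalysis to give the ketal (S)-18-methylicosyl 3,3-bis{[(S)-18-methylicosyl]oxy}-7-oxabicyclo[2.2.1]hept-5-ene-2-carboxylate F3, the counterpart of the well-known methoxide ketalisation of such bromides. Hydrolysis with 1 M aq HCl in THF then returns to the route at 13 and gives back two equivalents of 6 for reuse in step 4.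

Step 4 (propiolate formation). Propiolic acid may oligomerise or decarboxylate during the long reflux, and the alcohol may add across the triple bond under acid, so that the valuable alcohol 6 is only partly esterified. The fallback reaches the dienophile another way. Setting out from 6, Steglich esterification with commercial 3-(trimethylsilyl)propiolic acid (N,N'-dicyclohexylcarbodiimide, catalytic 4-(dimethylamino)pyridine, CH2Cl2, 0 °C) gives (S)-18-methylicosyl 3-(trimethylsilyl)propiolate F4. N-bromosuccinimide with catalytic AgNO3 in acetone then effects direct bromodesilylation of the silylalkyne, so the sequence bypasses 8 and comes back to the route at 9.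

**Further compounds**

F0 | step 8 | none | none
F1 | step 7 | sodium (S)-18-methylicosan-1-olate | CC[C@H](C)CCCCCCCCCCCCCCCCC[O-].[Na+]
F2 | step 7 | (S)-18-methylicosyl 3-{[(S)-18-methylicosyl]oxy}-7-oxabicyclo[2.2.1]hepta-2,5-diene-2-carboxylate (both bridgehead configurations) | CC[C@H](C)CCCCCCCCCCCCCCCCCOC(=O)C1=C(OCCCCCCCCCCCCCCCCC[C@@H](C)CC)C2OC1C=C2
F3 | step 7 | (S)-18-methylicosyl 3,3-bis{[(S)-18-methylicosyl]oxy}-7-oxabicyclo[2.2.1]hept-5-ene-2-carboxylate (mixture of diastereomers) | CC[C@H](C)CCCCCCCCCCCCCCCCCOC(=O)C1C(OCCCCCCCCCCCCCCCCC[C@@H](C)CC)(OCCCCCCCCCCCCCCCCC[C@@H](C)CC)C2OC1C=C2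
F4 | step 4 | (S)-18-methylicosyl 3-(trimethylsilyl)propiolate | CC[C@H](C)CCCCCCCCCCCCCCCCCOC(=O)C#C[Si](C)(C)C
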